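## Retrosynthetic overview

1. The target comes from acetylation, desilylation and Mannich methylenation of a cis-fused macrocyclic γ-lactone, itself made from a macrocyclic 1,4-diol by oxidative lactonisation.
2. Key disconnection C5–C6 of ring A (14-membered carbocycle). This bond is the central CH2–CH2 link of the skipped 1,5-diene C3=C4–C5–C6–C7=C8, so both carbons are allylic. C5 becomes the CH2 terminus of an η3-allylpalladium unit (from an allylic acetate) and C6 a sulfonyl-stabilised allyl anion; the sulfonyl group is removed by hydride in the same operation.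
3. The seco precursor carries ring B (γ-lactone), closed first by oxidative lactonisation of an acyclic syn-homoallylic alcohol. C1 and C2 are set together in one acid-catalysed allylboration of an (E)-enal (C2–C5) with a (Z)-allylboronate.
4. The allylboronate comes from a tetraene built from an ynoate (syn-carbocupration fixes C7=C8 and the C19 oxygen), a Riley oxidation, and 3-sulfolene as butadiene carrier (C14, C1, C15, C16).
5. Ring order: ring B (step 14; it also masks the C2 and C16 oxygens and is reduced during the key step), then ring A (step 17), then ring B again (step 18).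

Key step: step 17

Remark on numbering: cembrane numbering is used. C1 is the ring CH bearing the lactone α-carbon C15 (C16 carbonyl, C17 exocyclic CH2), C2 the ring CH–O, then C3=C4(C18H3), C5, C6, C7=C8(C19H2O), C9, C10, C11=C12(C20H3), C13, C14. TBS = tert-butyldimethylsilyl, TBDPS = tert-butyldiphenylsilyl.

Assumption: the four starting materials and all reagents are taken as commercial. (R)-TRIP is assumed to direct the allyl group to the re face of the enal, as with simple aldehydes; if the sense is opposite, the enantiomeric acid is used.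

## Route

Step 1
Reactants: 1 1,1-diethoxy-3-methylbut-2-ene
Product: 2 (2E)-4,4-diethoxy-2-methylbut-2-en-1-ol
Conditions: SeO2 (cat.), t-BuOOH, CH2Cl2, 0 °C to rt
Reagents that add atoms: tert-butyl hydroperoxide, CC(C)(C)OO
Why: Riley allylic oxidation (ene reaction with SeO2, then [2,3]-sigmatropic shift) attacks the methyl group trans to the larger alkene substituent, so the E allylic alcohol that becomes C3=C4–C5 should form.

Step 2
Reactants: 2 (2E)-4,4-diethoxy-2-methylbut-2-en-1-ol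
Product: 3 (2E)-4,4-diethoxy-2-methylbut-2-en-1-yl acetate
Conditions: Ac2O, pyridine, DMAP (cat.), CH2Cl2, 0 °C
Reagents that add atoms: acetic anhydride, CC(=O)OC(C)=O
Why: DMAP-catalysed acyl transfer esterifies the primary allylic alcohol; this acetate is the later leaving group at C5.

Step 3
Reactants: 3 (2E)-4,4-diethoxy-2-methylbut-2-en-1-yl acetate
Product: 4 (2E)-2-methyl-4-oxobut-2-en-1-yl acetate
Conditions: PPTS (cat.), acetone–H2O, rt
Reagents that add atoms: water, O
Why: Acid-catalysed acetal hydrolysis should free the enal without touching the allylic acetate or the E alkene.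

Step 4
Reactants: 5 tert-butyl(diphenyl)(prop-2-yn-1-yloxy)silane
Product: 7 ethyl 4-[(tert-butyldiphenylsilyl)oxy]but-2-ynoate, via lithium acetylide 6 (not isolated)
Conditions: n-BuLi, THF, −78 °C; then ClCO2Et, −78 to 0 °C
Reagents that add atoms: ethyl chloroformate, CCOC(=O)Cl
Why: C-acylation of the lithium acetylide by the chloroformate gives the ynoate that serves as conjugate acceptor in step 5.

Step 5
Reactants: 7 ethyl 4-[(tert-butyldiphenylsilyl)oxy]but-2-ynoate; 8 5-bromo-2-methylpent-2-ene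
Product: 10 ethyl (2Z)-3-[(TBDPS-oxy)methyl]-7-methylocta-2,6-dienoate, via Grignard reagent 9 (not isolated)
Conditions: 8, Mg, THF; CuBr·SMe2, −40 °C; then 7, −78 °C; NH4Cl–MeOH at −78 °C
Reagents that add atoms: none
Why: syn-Carbocupration (conjugate addition of the organocopper reagent) and cold protonation place the new alkyl chain cis to H, so the ester carbon (C6) and the silyloxymethyl group (C19) end up cis on C7=C8 as in the target.

Step 6
Reactants: 10 ethyl (2Z)-3-[(TBDPS-oxy)methyl]-7-methylocta-2,6-dienoate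
Product: 11 ethyl (2Z,6E)-8-hydroxy-3-[(TBDPS-oxy)methyl]-7-methylocta-2,6-dienoate
Conditions: SeO2 (cat.), t-BuOOH, salicylic acid (cat.), CH2Cl2, rt
Reagents that add atoms: tert-butyl hydroperoxide, CC(C)(C)OO
Why: Riley oxidation should hydroxylate the E-methyl group of the electron-rich terminal alkene (C13), while the ester-conjugated alkene is deactivated.

Step 7
Reactants: 11 ethyl (2Z,6E)-8-hydroxy-3-[(TBDPS-oxy)methyl]-7-methylocta-2,6-dienoate
Product: 12 ethyl (2Z,6E)-8-bromo-3-[(TBDPS-oxy)methyl]-7-methylocta-2,6-dienoate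
Conditions: PBr3, Et2O, 0 °C
Reagents that add atoms: phosphorus tribromide, BrP(Br)Br
Why: SN2 bromination through the bromophosphite converts the primary allylic alcohol into the bromide at low temperature without allylic shift.

Step 8
Reactants: 12 ethyl (2Z,6E)-8-bromo-3-[(TBDPS-oxy)methyl]-7-methylocta-2,6-dienoate; 13 2,5-dihydrothiophene 1,1-dioxide (3-sulfolene)
Product: 14 ethyl (2Z,6E)-8-(1,1-dioxo-2,5-dihydrothiophen-2-yl)-3-[(TBDPS-oxy)methyl]-7-methylocta-2,6-dienoate
Conditions: LiN(SiMe3)2 added to 12 + 13, THF–HMPA, −78 °C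
Reagents that add atoms: none
Why: α-Alkylation of the 3-sulfolene anion (a masked butadienyl anion, generated in the presence of the electrophile) attaches C14–C1–C15–C16 by SN2 displacement of the allylic bromide.

Step 9
Reactants: 14 ethyl (2Z,6E)-8-(1,1-dioxo-2,5-dihydrothiophen-2-yl)-3-[(TBDPS-oxy)methyl]-7-methylocta-2,6-dienoate
Product: 15 ethyl (2Z,6E,9E)-3-[(TBDPS-oxy)methyl]-7-methyldodeca-2,6,9,11-tetraenoate
Conditions: NaHCO3, toluene, 110 °C
Reagents that add atoms: none
Why: Thermal cheletropic extrusion of SO2 (disrotatory) should unmask the E-configured 1-substituted 1,3-diene.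

Step 10
Reactants: 15 ethyl (2Z,6E,9E)-3-[(TBDPS-oxy)methyl]-7-methyldodeca-2,6,9,11-tetraenoate
Product: 16 (2Z,6E,9E)-3-[(TBDPS-oxy)methyl]-7-methyldodeca-2,6,9,11-tetraen-1-ol
Conditions: i-Bu2AlH, CH2Cl2, −78 °C
Reagents that add atoms: none
Why: 1,2-Reduction of the enoate by the aluminium hydride gives the C6 allylic alcohol and leaves the diene and the silyl ether untouched.

Step 11
Reactants: 16 (2Z,6E,9E)-3-[(TBDPS-oxy)methyl]-7-methyldodeca-2,6,9,11-tetraen-1-ol
Product: 17 TBS ether of 16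
Conditions: t-BuMe2SiCl, imidazole, DMF, rt
Reagents that add atoms: tert-butyldimethylsilyl chloride, CC(C)(C)[Si](C)(C)Cl
Why: Silylation masks the C6 alcohol as a group inert to the nickel, borane and oxidation steps that can later be turned directly into the bromide.

Step 12
Reactants: 17 TBS ether of 16; 4 (2E)-2-methyl-4-oxobut-2-en-1-yl acetate
Product: 19 (2E,4R,5S,8E,12Z)-14-(TBS-oxy)-12-[(TBDPS-oxy)methyl]-5-ethenyl-4-hydroxy-2,8-dimethyltetradeca-2,8,12-trien-1-yl acetate, via Z-allylboronate 18 (not isolated)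
Conditions: HBpin, Ni(cod)2 (cat.), PCy3 (cat.), toluene, rt; silica plug; then 4, (R)-TRIP (5 mol %), toluene, −30 °C
Reagents that add atoms: none
Why: Nickel-catalysed 1,4-hydroboration of the terminal diene should give the Z-allylboronate, and chiral phosphoric acid-catalysed allylboration through a chair-like six-membered transition state turns the Z geometry into the syn C1/C2 relationship while the acid selects the aldehyde face and so the absolute configuration of both new stereocentres.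

Step 13
Reactants: 19 (2E,4R,5S,8E,12Z)-14-(TBS-oxy)-12-[(TBDPS-oxy)methyl]-5-ethenyl-4-hydroxy-2,8-dimethyltetradeca-2,8,12-trien-1-yl acetate
Product: 21 (2E,4R,5S,8E,12Z)-14-(TBS-oxy)-12-[(TBDPS-oxy)methyl]-4-hydroxy-5-(2-hydroxyethyl)-2,8-dimethyltetradeca-2,8,12-trien-1-yl acetate, via bis-borane adduct 20 (not isolated)
Conditions: 9-BBN (2.2 equiv), THF, 0 °C to rt; then 30% H2O2, pH 7 buffer
Reagents that add atoms: hydrogen peroxide, OO
Why: Hydroboration–oxidation with the bulky borane is selective for the monosubstituted alkene over the three trisubstituted ones and places the hydroxyl group on C16 (anti-Markovnikov).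

Step 14
Reactants: 21 (2E,4R,5S,8E,12Z)-14-(TBS-oxy)-12-[(TBDPS-oxy)methyl]-4-hydroxy-5-(2-hydroxyethyl)-2,8-dimethyltetradeca-2,8,12-trien-1-yl acetate
Product: 22 (4S,5R)-5-[(1E)-3-acetoxy-2-methylprop-1-en-1-yl]-4-[(3E,7Z)-9-(TBS-oxy)-7-[(TBDPS-oxy)methyl]-3-methylnona-3,7-dien-1-yl]oxolan-2-one
Conditions: TEMPO (cat.), PhI(OAc)2, CH2Cl2, rt
Reagents that add atoms: none
Why: Oxoammonium oxidation of the primary alcohol to the aldehyde, lactol formation with the C2 hydroxyl and a second oxidation give the cis-γ-lactone (oxidative lactonisation), which also masks the C2 oxygen for the key step and leaves C1 and C2 untouched.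

Step 15
Reactants: 22 (4S,5R)-5-[(1E)-3-acetoxy-2-methylprop-1-en-1-yl]-4-[(3E,7Z)-9-(TBS-oxy)-7-[(TBDPS-oxy)methyl]-3-methylnona-3,7-dien-1-yl]oxolan-2-one
Product: 23 (4S,5R)-5-[(1E)-3-acetoxy-2-methylprop-1-en-1-yl]-4-[(3E,7Z)-9-bromo-7-[(TBDPS-oxy)methyl]-3-methylnona-3,7-dien-1-yl]oxolan-2-one
Conditions: Ph3PBr2, CH2Cl2, 0 °C
Reagents that add atoms: dibromotriphenylphosphorane, BrP(Br)(c1ccccc1)(c1ccccc1)c1ccccc1
Why: The phosphorane activates the less hindered primary dimethylsilyl ether as a silyloxyphosphonium ion that bromide displaces by SN2, which should leave the bulkier diphenylsilyl ether, the acetate and the alkene geometry intact.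

Step 16
Reactants: 23 (4S,5R)-5-[(1E)-3-acetoxy-2-methylprop-1-en-1-yl]-4-[(3E,7Z)-9-bromo-7-[(TBDPS-oxy)methyl]-3-methylnona-3,7-dien-1-yl]oxolan-2-one
Product: 24 (4S,5R)-5-[(1E)-3-acetoxy-2-methylprop-1-en-1-yl]-4-[(3E,7Z)-9-(benzenesulfonyl)-7-[(TBDPS-oxy)methyl]-3-methylnona-3,7-dien-1-yl]oxolan-2-one
Conditions: PhSO2Na, DMF, rt
Reagents that add atoms: sodium benzenesulfinate, [Na+].[O-]S(=O)c1ccccc1
Why: SN2 S-alkylation of the sulfinate by the primary allylic bromide installs the sulfonyl group that acidifies C6, with no metal-allyl intermediate that could scramble the C7=C8 geometry.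

Step 17
Reactants: 24 (4S,5R)-5-[(1E)-3-acetoxy-2-methylprop-1-en-1-yl]-4-[(3E,7Z)-9-(benzenesulfonyl)-7-[(TBDPS-oxy)methyl]-3-methylnona-3,7-dien-1-yl]oxolan-2-one
Product: 27 (1R,2E,6Z,10E,14S)-14-(2-hydroxyethyl)-7-[(TBDPS-oxy)methyl]-3,11-dimethylcyclotetradeca-2,6,10-trien-1-ol, via sodium salt 25 (not isolated), via macrocyclic sulfone lactone 26 (not isolated)
Conditions: NaH, THF, 0 °C; slow addition to Pd(PPh3)4 (10 mol %), dppp (12 mol %), THF, 65 °C (2 mM); then LiBHEt3, −78 °C to 0 °C; H2O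
Reagents that add atoms: none
Why: NaH removes the proton between the sulfonyl group and the C7=C8 alkene to give allyl anion 25, zerovalent palladium ionises the primary allylic acetate to the syn-η3-allyl complex over C3–C4–C5, and the soft carbanion attacks the CH2 terminus C5 opposite to palladium (Tsuji–Trost allylic alkylation run as a macrocyclisation, closest known type: palladium-catalysed closure of medium and large carbocycles from sulfonyl-stabilised anions and allylic acetates); after cooling, LiBHEt3 first reduces the lactone to the diol at −78 °C and then, on warming, the same palladium–dppp catalyst ionises the new allylic sulfone and hydride is delivered to C6 (palladium-catalysed hydride desulfonylation of allylic sulfones). Ring A is closed in the exo mode at the unsubstituted allyl terminus (14 ring atoms), whereas attack at C3 would give a 12-membered ring with a branched carbon next to C2 and is sterically disfavoured; ring B is not formed here but opened, and is re-closed in step 18. No stereocentre of the target is created: C6 is a transient stereocentre erased by the desulfonylation, C1 is remote, and C2 should keep its configuration because a reversible ionisation of its allylic C–O bond returns the carboxylate with double inversion. The step needs chemoselectivity (acetate before lactone, secured by the primary versus secondary allylic position), regioselectivity (C5 and α-attack of the anion, secured by the substitution pattern) and retention of three alkene geometries: 3E is held in the syn-allyl complex, and the C7=C8 unit is no metal-allyl species during ring closure and only briefly one in the hydride stage, where capture at the less substituted C6 should be faster than syn–anti exchange through a tertiary σ-complex at C8. High dilution and slow addition of 25 keep oligomerisation down.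

Step 18
Reactants: 27 (1R,2E,6Z,10E,14S)-14-(2-hydroxyethyl)-7-[(TBDPS-oxy)methyl]-3,11-dimethylcyclotetradeca-2,6,10-trien-1-ol
Product: 28 (1S,2R,3E,7Z,11E)-19-(TBDPS-oxy)cembra-3,7,11-trien-16,2-olide (cis-fused)
Conditions: TEMPO (cat.), PhI(OAc)2, CH2Cl2, rt
Reagents that add atoms: none
Why: The same oxidative lactonisation re-forms the cis-fused γ-lactone from the C16 primary alcohol and the C2 allylic alcohol.

Step 19
Reactants: 28 (1S,2R,3E,7Z,11E)-19-(TBDPS-oxy)cembra-3,7,11-trien-16,2-olide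
Product: 31 (1S,2S,3E,7Z,11E)-19-(TBDPS-oxy)cembra-3,7,11,15(17)-tetraen-16,2-olide, via Mannich base 29 (not isolated), via methiodide 30 (not isolated)
Conditions: LiN(i-Pr)2, THF, −78 °C; CH2=NMe2+ I−; then MeI, MeOH; aq NaHCO3
Reagents that add atoms: Eschenmoser's salt (N,N-dimethylmethyleneiminium iodide), C=[N+](C)C.[I-]
Why: Aminomethylation of the lactone enolate (Mannich reaction), N-methylation and base-induced β-elimination of trimethylamine introduce the exocyclic methylene at C15 without affecting C1 or C2.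

Step 20
Reactants: 31 (1S,2S,3E,7Z,11E)-19-(TBDPS-oxy)cembra-3,7,11,15(17)-tetraen-16,2-olide
Product: 32 (1S,2S,3E,7Z,11E)-19-hydroxycembra-3,7,11,15(17)-tetraen-16,2-olide
Conditions: Bu4NF, AcOH, THF, 0 °C to rt
Reagents that add atoms: none
Why: Fluoride-induced Si–O cleavage, buffered with acetic acid to protect the α-methylene lactone from conjugate addition, frees the C19 alcohol.

Step 21
Reactants: 32 (1S,2S,3E,7Z,11E)-19-hydroxycembra-3,7,11,15(17)-tetraen-16,2-olide
Product: 33 (1S,2S,3E,7Z,11E)-19-acetoxycembra-3,7,11,15(17)-tetraen-16,2-olide (target)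
Conditions: Ac2O, pyridine, DMAP (cat.), CH2Cl2, 0 °C
Reagents that add atoms: acetic anhydride, CC(=O)OC(C)=O
Why: DMAP-catalysed acetylation of the primary allylic alcohol completes the target.

## Compound list

1 | 1,1-diethoxy-3-methylbut-2-ene | CCOC(OCC)C=C(C)C | starting material
2 | (2E)-4,4-diethoxy-2-methylbut-2-en-1-ol | CCOC(OCC)/C=C(\C)CO | intermediate
3 | (2E)-4,4-diethoxy-2-methylbut-2-en-1-yl acetate | CCOC(OCC)/C=C(\C)COC(C)=O | intermediate
4 | (2E)-2-methyl-4-oxobut-2-en-1-yl acetate | O=C/C=C(\C)COC(C)=O | intermediate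
5 | tert-butyl(diphenyl)(prop-2-yn-1-yloxy)silane | C#CCO[Si](c1ccccc1)(c1ccccc1)C(C)(C)C | starting material
6 | lithium acetylide of 5 | [Li]C#CCO[Si](c1ccccc1)(c1ccccc1)C(C)(C)C | intermediate (not isolated)
7 | ethyl 4-[(tert-butyldiphenylsilyl)oxy]but-2-ynoate | CCOC(=O)C#CCO[Si](c1ccccc1)(c1ccccc1)C(C)(C)C | intermediate
8 | 5-bromo-2-methylpent-2-ene | CC(C)=CCCBr | starting material
9 | (4-methylpent-3-en-1-yl)magnesium bromide | CC(C)=CCC[Mg]Br | intermediate (not isolated)
10 | ethyl (2Z)-3-[(TBDPS-oxy)methyl]-7-methylocta-2,6-dienoate | CCOC(=O)/C=C(\CO[Si](c1ccccc1)(c1ccccc1)C(C)(C)C)CCC=C(C)C | intermediate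
11 | ethyl (2Z,6E)-8-hydroxy-3-[(TBDPS-oxy)methyl]-7-methylocta-2,6-dienoate | CCOC(=O)/C=C(\CO[Si](c1ccccc1)(c1ccccc1)C(C)(C)C)CC/C=C(\C)CO | intermediate
12 | ethyl (2Z,6E)-8-bromo-3-[(TBDPS-oxy)methyl]-7-methylocta-2,6-dienoate | CCOC(=O)/C=C(\CO[Si](c1ccccc1)(c1ccccc1)C(C)(C)C)CC/C=C(\C)CBr | intermediate
13 | 2,5-dihydrothiophene 1,1-dioxide (3-sulfolene) | O=S1(=O)CC=CC1 | starting material
14 | ethyl (2Z,6E)-8-(1,1-dioxo-2,5-dihydrothiophen-2-yl)-3-[(TBDPS-oxy)methyl]-7-methylocta-2,6-dienoate (racemic at the ring carbon) | CCOC(=O)/C=C(\CO[Si](c1ccccc1)(c1ccccc1)C(C)(C)C)CC/C=C(\C)CC1C=CCS1(=O)=O | intermediate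
15 | ethyl (2Z,6E,9E)-3-[(TBDPS-oxy)methyl]-7-methyldodeca-2,6,9,11-tetraenoate | CCOC(=O)/C=C(\CO[Si](c1ccccc1)(c1ccccc1)C(C)(C)C)CC/C=C(\C)C/C=C/C=C | intermediate
16 | (2Z,6E,9E)-3-[(TBDPS-oxy)methyl]-7-methyldodeca-2,6,9,11-tetraen-1-ol | OC/C=C(\CO[Si](c1ccccc1)(c1ccccc1)C(C)(C)C)CC/C=C(\C)C/C=C/C=C | intermediate
17 | TBS ether of 16 | CC(C)(C)[Si](C)(C)OC/C=C(\CO[Si](c1ccccc1)(c1ccccc1)C(C)(C)C)CC/C=C(\C)C/C=C/C=C | intermediate
18 | 2-[(2Z,6E,10Z)-12-(TBS-oxy)-10-[(TBDPS-oxy)methyl]-6-methyldodeca-2,6,10-trien-1-yl]-4,4,5,5-tetramethyl-1,3,2-dioxaborolane | CC(C)(C)[Si](C)(C)OC/C=C(\CO[Si](c1ccccc1)(c1ccccc1)C(C)(C)C)CC/C=C(\C)CC/C=C\CB1OC(C)(C)C(C)(C)O1 | intermediate (not isolated)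
19 | (2E,4R,5S,8E,12Z)-14-(TBS-oxy)-12-[(TBDPS-oxy)methyl]-5-ethenyl-4-hydroxy-2,8-dimethyltetradeca-2,8,12-trien-1-yl acetate | O[C@H]([C@H](C=C)CC/C(C)=C/CC/C(CO[Si](c1ccccc1)(c1ccccc1)C(C)(C)C)=C/CO[Si](C)(C)C(C)(C)C)/C=C(\C)COC(C)=O | intermediate
20 | bis(9-borabicyclo[3.3.1]non-9-yl) adduct of 19 (O-borinate at C4, B-alkyl at the former CH2= carbon) | O(B1C2CCCC1CCC2)[C@H]([C@H](CCB1C2CCCC1CCC2)CC/C(C)=C/CC/C(CO[Si](c1ccccc1)(c1ccccc1)C(C)(C)C)=C/CO[Si](C)(C)C(C)(C)C)/C=C(\C)COC(C)=O | intermediate (not isolated)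
21 | (2E,4R,5S,8E,12Z)-14-(TBS-oxy)-12-[(TBDPS-oxy)methyl]-4-hydroxy-5-(2-hydroxyethyl)-2,8-dimethyltetradeca-2,8,12-trien-1-yl acetate | O[C@H]([C@H](CCO)CC/C(C)=C/CC/C(CO[Si](c1ccccc1)(c1ccccc1)C(C)(C)C)=C/CO[Si](C)(C)C(C)(C)C)/C=C(\C)COC(C)=O | intermediate
22 | (4S,5R)-5-[(1E)-3-acetoxy-2-methylprop-1-en-1-yl]-4-[(3E,7Z)-9-(TBS-oxy)-7-[(TBDPS-oxy)methyl]-3-methylnona-3,7-dien-1-yl]oxolan-2-one | O=C1O[C@@H](/C=C(\C)COC(C)=O)[C@@H](CC/C(C)=C/CC/C(CO[Si](c2ccccc2)(c2ccccc2)C(C)(C)C)=C/CO[Si](C)(C)C(C)(C)C)C1 | intermediate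
23 | (4S,5R)-5-[(1E)-3-acetoxy-2-methylprop-1-en-1-yl]-4-[(3E,7Z)-9-bromo-7-[(TBDPS-oxy)methyl]-3-methylnona-3,7-dien-1-yl]oxolan-2-one | O=C1O[C@@H](/C=C(\C)COC(C)=O)[C@@H](CC/C(C)=C/CC/C(CO[Si](c2ccccc2)(c2ccccc2)C(C)(C)C)=C/CBr)C1 | intermediate
24 | (4S,5R)-5-[(1E)-3-acetoxy-2-methylprop-1-en-1-yl]-4-[(3E,7Z)-9-(benzenesulfonyl)-7-[(TBDPS-oxy)methyl]-3-methylnona-3,7-dien-1-yl]oxolan-2-one | O=C1O[C@@H](/C=C(\C)COC(C)=O)[C@@H](CC/C(C)=C/CC/C(CO[Si](c2ccccc2)(c2ccccc2)C(C)(C)C)=C/CS(=O)(=O)c2ccccc2)C1 | intermediate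
25 | sodium salt of 24 (carbanion at the sulfonyl-bearing carbon) | [Na+].O=C1O[C@@H](/C=C(\C)COC(C)=O)[C@@H](CC/C(C)=C/CC/C(CO[Si](c2ccccc2)(c2ccccc2)C(C)(C)C)=C/[CH-]S(=O)(=O)c2ccccc2)C1 | intermediate (not isolated)
26 | (1S,2R,3E,7Z,11E)-6-(benzenesulfonyl)-19-(TBDPS-oxy)cembra-3,7,11-trien-16,2-olide (both C6 epimers) | C1C(=O)O[C@H]2/C=C(\C)CC(S(=O)(=O)c3ccccc3)/C=C(\CO[Si](c3ccccc3)(c3ccccc3)C(C)(C)C)CC/C=C(\C)CC[C@@H]12 | intermediate (not isolated)
27 | (1R,2E,6Z,10E,14S)-14-(2-hydroxyethyl)-7-[(TBDPS-oxy)methyl]-3,11-dimethylcyclotetradeca-2,6,10-trien-1-ol | OCC[C@@H]1CC/C(C)=C/CC/C(CO[Si](c2ccccc2)(c2ccccc2)C(C)(C)C)=C/CC/C(C)=C/[C@@H]1O | intermediate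
28 | (1S,2R,3E,7Z,11E)-19-(TBDPS-oxy)cembra-3,7,11-trien-16,2-olide (cis-fused) | C1C(=O)O[C@H]2/C=C(\C)CC/C=C(\CO[Si](c3ccccc3)(c3ccccc3)C(C)(C)C)CC/C=C(\C)CC[C@@H]12 | intermediate
29 | 17-(dimethylamino) derivative of 28 (α-(dimethylaminomethyl) lactone, C15 epimers) | CN(C)CC1C(=O)O[C@H]2/C=C(\C)CC/C=C(\CO[Si](c3ccccc3)(c3ccccc3)C(C)(C)C)CC/C=C(\C)CC[C@@H]12 | intermediate (not isolated)
30 | N-methyl iodide of 29 | C[N+](C)(C)CC1C(=O)O[C@H]2/C=C(\C)CC/C=C(\CO[Si](c3ccccc3)(c3ccccc3)C(C)(C)C)CC/C=C(\C)CC[C@@H]12.[I-] | intermediate (not isolated)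
31 | (1S,2S,3E,7Z,11E)-19-(TBDPS-oxy)cembra-3,7,11,15(17)-tetraen-16,2-olide | C=C1C(=O)O[C@H]2/C=C(\C)CC/C=C(\CO[Si](c3ccccc3)(c3ccccc3)C(C)(C)C)CC/C=C(\C)CC[C@@H]12 | intermediate
32 | (1S,2S,3E,7Z,11E)-19-hydroxycembra-3,7,11,15(17)-tetraen-16,2-olide | C=C1C(=O)O[C@H]2/C=C(\C)CC/C=C(\CO)CC/C=C(\C)CC[C@@H]12 | intermediate
33 | (1S,2S,3E,7Z,11E)-19-acetoxycembra-3,7,11,15(17)-tetraen-16,2-olide | C=C1C(=O)O[C@H]2/C=C(\C)CC/C=C(\COC(C)=O)CC/C=C(\C)CC[C@@H]12 | target

## Step count and risks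

Total step count: 21. Longest linear sequence: 18 steps (5 to 33, steps 4 to 21); the enal branch (steps 1 to 3) joins in step 12.

Steps most likely to fail:

1. Step 17. Ring closure may lose to intermolecular alkylation (oligomers), the anion may attack the internal allyl terminus or the acetate carbonyl, and the C7=C8 geometry may leak during the hydride stage. Fallback: from 24 the acetate would be removed (K2CO3, MeOH, 0 °C, then PPTS to re-close any opened lactone) to give seco-sulfone alcohol F1. MsCl, LiCl and 2,4,6-collidine in DMF would turn this into seco-sulfone chloride F2. Slow addition of F2 to KN(SiMe3)2 in THF (−78 °C to rt, 1 mM) would close ring A by a plain intramolecular SN2 alkylation of the sulfonyl anion, with no metal-allyl intermediate, giving 26. PdCl2(dppp) and LiBHEt3 (−78 to 0 °C) would then give 27, where the route is rejoined.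

2. Step 12. The Z geometry of the allylboronate may erode, uncatalysed background addition may compete, and residual phosphine may deactivate the acid, all of which would lower diastereo- and enantioselectivity. Fallback: from 17 the boronate 18 would be isolated and oxidised (NaBO3, THF–H2O) to Z-allylic alcohol F3. N-Chlorosuccinimide and Me2S would give Z-allylic chloride F4, and HSiCl3, CuCl and i-Pr2NEt in Et2O would give Z-allyltrichlorosilane F5. Addition of F5 to enal 4 with a chiral 2,2'-bipyrrolidine-derived bisphosphoramide (cat.) and i-Pr2NEt in CH2Cl2 at −78 °C goes through a closed chair siliconate, so the Z reagent should again give the syn adduct 19 under Lewis-base control.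

3. Step 15. The second silyl ether may be cleaved, or allylic transposition may occur during bromide formation. Fallback: from 22, HF·pyridine buffered with pyridine in THF at 0 °C would remove only the dimethylsilyl ether and give lactone alcohol F6. CBr4 and PPh3 (Appel reaction, CH2Cl2, 0 °C) would then give 23.

Further compounds
F1 | step 17 | seco-sulfone alcohol: (4S,5R)-4-[(3E,7Z)-9-(benzenesulfonyl)-7-[(TBDPS-oxy)methyl]-3-methylnona-3,7-dien-1-yl]-5-[(1E)-3-hydroxy-2-methylprop-1-en-1-yl]oxolan-2-one | O=C1O[C@@H](/C=C(\C)CO)[C@@H](CC/C(C)=C/CC/C(CO[Si](c2ccccc2)(c2ccccc2)C(C)(C)C)=C/CS(=O)(=O)c2ccccc2)C1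
F2 | step 17 | seco-sulfone chloride: (4S,5R)-4-[(3E,7Z)-9-(benzenesulfonyl)-7-[(TBDPS-oxy)methyl]-3-methylnona-3,7-dien-1-yl]-5-[(1E)-3-chloro-2-methylprop-1-en-1-yl]oxolan-2-one | O=C1O[C@@H](/C=C(\C)CCl)[C@@H](CC/C(C)=C/CC/C(CO[Si](c2ccccc2)(c2ccccc2)C(C)(C)C)=C/CS(=O)(=O)c2ccccc2)C1
F3 | step 12 | Z-allylic alcohol: (2Z,6E,10Z)-12-(TBS-oxy)-10-[(TBDPS-oxy)methyl]-6-methyldodeca-2,6,10-trien-1-ol | CC(C)(C)[Si](C)(C)OC/C=C(\CO[Si](c1ccccc1)(c1ccccc1)C(C)(C)C)CC/C=C(\C)CC/C=C\CO
F4 | step 12 | Z-allylic chloride: (2Z,6E,10Z)-1-chloro-12-(TBS-oxy)-10-[(TBDPS-oxy)methyl]-6-methyldodeca-2,6,10-triene | CC(C)(C)[Si](C)(C)OC/C=C(\CO[Si](c1ccccc1)(c1ccccc1)C(C)(C)C)CC/C=C(\C)CC/C=C\CCl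
F5 | step 12 | Z-allyltrichlorosilane: trichloro[(2Z,6E,10Z)-12-(TBS-oxy)-10-[(TBDPS-oxy)methyl]-6-methyldodeca-2,6,10-trien-1-yl]silane | CC(C)(C)[Si](C)(C)OC/C=C(\CO[Si](c1ccccc1)(c1ccccc1)C(C)(C)C)CC/C=C(\C)CC/C=C\C[Si](Cl)(Cl)Cl
F6 | step 15 | lactone alcohol: (4S,5R)-5-[(1E)-3-acetoxy-2-methylprop-1-en-1-yl]-4-[(3E,7Z)-9-hydroxy-7-[(TBDPS-oxy)methyl]-3-methylnona-3,7-dien-1-yl]oxolan-2-one | O=C1O[C@@H](/C=C(\C)COC(C)=O)[C@@H](CC/C(C)=C/CC/C(CO[Si](c2ccccc2)(c2ccccc2)C(C)(C)C)=C/CO)C1
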